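**Retrosynthetic overview**
1. 18 ⇒ methyl ester 17 (saponification last). 17 ⇒ aromatic chromene 15 + prenyl bromide: the C8–prenyl bond is made by metal-free ion-pair-catalysed dearomative prenylation, which sets quaternary C8.
2. 15 ⇒ methyl ketone 14 (Wittig methylenation) ⇒ chromene 8 + enone 13: the C8–CH2 bond is made by primary-amine-catalysed conjugate addition with enantioselective protonation, which sets the side-chain CH.
3. 8 ⇒ acylphloroglucinol 5 + prenal (Knoevenagel/oxa-6π). 5 ⇒ phloroglucinol + (R)-2-methylbutanoic acid 2, which comes from asymmetric hydrogenation of tiglic acid (first stereocentre).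
4. 13 ⇒ acetylacetone + bromo ester 10 + formaldehyde (alkylation, then deacetylative methylenation).
5. Ring order: ring A (carbocycle) is bought as phloroglucinol, ring B (pyran) is closed in step 3, and ring A is dearomatised in step 8.

Assumption: the SMILES is read as 8R (ring carbon), 5R (side-chain carbon), 2R (acyl carbon) and E (acid alkene), with descriptors for the 7-hydroxy-5-oxo tautomer drawn; bromo ester 10 is taken as a catalogue compound.

**Step 1**
Reactants: 1 tiglic acid [(E)-2-methylbut-2-enoic acid]
Product: 2 (R)-2-methylbutanoic acid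
Conditions: Ru(OAc)2[(R)-H8-BINAP] (0.5 mol %), H2 (1.5 atm), MeOH, 20 °C
Reagents that add atoms: none
Why: Carboxylate-directed asymmetric hydrogenation of an (E)-2-alkyl-2-alkenoic acid is a standard substrate class for this catalyst (about 97% ee); the S ligand gives the S acid, so the R ligand sets the R centre, checked by the negative rotation of 2.

**Step 2**
Reactants: 2 (R)-2-methylbutanoic acid; 3 phloroglucinol
Product: 5 (2R)-2-methyl-1-(2,4,6-trihydroxyphenyl)butan-1-one, via (R)-2-methylbutanoyl chloride 4 (not isolated)
Conditions: (COCl)2 (1.1 equiv), DMF (cat.), CH2Cl2, 0 °C to rt; then 3, AlCl3 (3.5 equiv), CH2Cl2–MeNO2, 0 °C to rt; 1 M HCl work-up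
Reagents that add atoms: oxalyl chloride ClC(=O)C(=O)Cl (supplies the chlorine of 4 only; none of its atoms stay in 5)
Why: Friedel–Crafts acylation stops at the monoketone because the chelated product is deactivated, and the base-free conditions at or below room temperature avoid ketene formation, so the α-centre is kept.

**Step 3**
Reactants: 5 (2R)-2-methyl-1-(2,4,6-trihydroxyphenyl)butan-1-one; 6 3-methylbut-2-enal (prenal)
Product: 8 (2R)-1-(5,7-dihydroxy-2,2-dimethyl-2H-chromen-6-yl)-2-methylbutan-1-one, via ortho-quinone methide 7 (not isolated)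
Conditions: 6 (1.05 equiv), ethylenediammonium diacetate (20 mol %), toluene, 100 °C
Reagents that add atoms: none
Why: Knoevenagel condensation followed by oxa-6π electrocyclisation closes ring B, preferably through the never-chelated oxygen para to the acyl group; the minor 8-acyl regioisomer is removed by chromatography and no new stereocentre forms.

**Step 4**
Reactants: 9 acetylacetone (pentane-2,4-dione); 10 methyl (E)-4-bromo-2-methylbut-2-enoate
Product: 11 methyl (2E)-5-acetyl-2-methyl-6-oxohept-2-enoate
Conditions: 9 (1.3 equiv), K2CO3 (1.1 equiv), acetone, rt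
Reagents that add atoms: none
Why: SN2 C-alkylation of a soft 1,3-diketone enolate with a primary allylic bromide keeps the E alkene, and the mild base at room temperature holds back dialkylation and oxa-Michael closure.

**Step 5**
Reactants: 11 methyl (2E)-5-acetyl-2-methyl-6-oxohept-2-enoate
Product: 13 methyl (2E)-5-acetyl-2-methylhexa-2,5-dienoate, via hydroxymethyl diketone 12 (not isolated)
Conditions: 37% aq. HCHO (3 equiv), K2CO3 (1.0 equiv), THF–H2O, 0 °C to rt; used promptly (BHT)
Reagents that add atoms: formaldehyde C=O
Why: Aldol hydroxymethylation, retro-Claisen acetyl shift to oxygen and E1cB loss of acetate make up the known deacetylative methylenation of 3-alkylpentane-2,4-diones to 3-alkylbut-3-en-2-ones.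

**Step 6**
Reactants: 8 (2R)-1-(5,7-dihydroxy-2,2-dimethyl-2H-chromen-6-yl)-2-methylbutan-1-one; 13 methyl (2E)-5-acetyl-2-methylhexa-2,5-dienoate
Product: 14 methyl (2E,5R)-5-acetyl-6-{5,7-dihydroxy-2,2-dimethyl-6-[(2R)-2-methylbutanoyl]-2H-chromen-8-yl}-2-methylhex-2-enoate
Conditions: 13 (1.5 equiv), (1R,2R)-N1,N1-diethylcyclohexane-1,2-diamine·TfOH (20 mol %), CHCl3, 25 °C, 48–72 h
Reagents that add atoms: none
Why: Proposed new method: the primary amine condenses with 13 to an α-substituted vinyl iminium ion; the acidic phenol 8 (pKa about 8) gives its proton to the tertiary amine and attacks the CH2 terminus through C8, its only free nucleophilic carbon; rearomatisation makes the C–C bond formation irreversible; the neighbouring ammonium N–H then protonates one face of the enamine intramolecularly, setting C5 as R before hydrolysis releases 14, which should rest largely as its ring-chain hemiketal tautomer and so shield C5 from epimerisation. The closest known reactions are the primary–tertiary diamine catalysed Friedel–Crafts conjugate addition/enantioselective protonation of indoles on α-substituted vinyl ketones and acroleins, and the primary-amine catalysed Michael addition of 4-hydroxycoumarin to enones; neither has been shown for a chelated acylphloroglucinol. I cannot predict the sense of protonation with confidence, so the (1S,2S) catalyst is used if the first run shows the opposite sense; the minor C5 epimer is a diastereomer and is removed by chromatography.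

**Step 7**
Reactants: 14 methyl (2E,5R)-5-acetyl-6-{5,7-dihydroxy-2,2-dimethyl-6-[(2R)-2-methylbutanoyl]-2H-chromen-8-yl}-2-methylhex-2-enoate
Product: 15 methyl (2E,5R)-5-({5,7-dihydroxy-2,2-dimethyl-6-[(2R)-2-methylbutanoyl]-2H-chromen-8-yl}methyl)-2,6-dimethylhepta-2,6-dienoate
Conditions: Ph3PCH3Br (4.5 equiv), KN(SiMe3)2 (4.2 equiv), THF, 0 °C; add 14, 0 °C to rt; aq. NH4Cl
Reagents that add atoms: methyltriphenylphosphonium bromide C[P+](c1ccccc1)(c1ccccc1)c1ccccc1.[Br-]
Why: Wittig methylenation hits the only reactive carbonyl, because the aryl ketone is masked as a bis-phenolate and the enoate is inert; any competing enolisation goes to the CH3 side, so C5 stays R and is configurationally fixed once the ketone is gone.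

**Step 8**
Reactants: 15 methyl (2E,5R)-5-({5,7-dihydroxy-2,2-dimethyl-6-[(2R)-2-methylbutanoyl]-2H-chromen-8-yl}methyl)-2,6-dimethylhepta-2,6-dienoate; 16 prenyl bromide (1-bromo-3-methylbut-2-ene)
Product: 17 methyl (2E,5R)-5-({(8R)-7-hydroxy-2,2-dimethyl-6-[(2R)-2-methylbutanoyl]-8-(3-methylbut-2-en-1-yl)-5-oxo-5,8-dihydro-2H-chromen-8-yl}methyl)-2,6-dimethylhepta-2,6-dienoate
Conditions: 16 (1.2 equiv), homochiral N-spiro bis(binaphthyl) quaternary ammonium bromide bearing 3,4,5-trifluorophenyl groups at the 3,3' positions (5 mol %, catalyst enantiomer chosen for the required face of C8), Cs2CO3 (2 equiv), toluene, −20 °C; pH 4 buffer work-up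
Reagents that add atoms: none
Why: Proposed new method: solid Cs2CO3 deprotonates 15, and the flat anion (electronically a 2-alkyl cyclic β-dicarbonyl enolate across O7–C7–C8) enters toluene only as a tight ion pair with the chiral ammonium cation; the cation sits at the O7/acyl-oxygen pocket and its aryl wings cover one face of C8, so soft prenyl bromide alkylates C8 irreversibly by SN2 from the open face, setting the quaternary centre as R under catalyst control and giving the chelated β-triketone enol. The closest known reactions are the racemic base-mediated alkylative dearomatisation of 3-alkylacylphloroglucinols with prenyl bromide (hop β-acid chemistry) and the asymmetric phase-transfer alkylation of 2-substituted cyclic β-keto esters to all-carbon quaternary centres; a stereoselective intermolecular prenylative dearomatisation of this kind is not known. The facial sense also cannot be predicted with confidence, so it is to be established on the first run; the minor C8 epimer is a diastereomer and is removed by chromatography.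

**Step 9**
Reactants: 17 methyl ester of the target
Product: 18 (2E,5R)-5-({(8R)-7-hydroxy-2,2-dimethyl-6-[(2R)-2-methylbutanoyl]-8-(3-methylbut-2-en-1-yl)-5-oxo-5,8-dihydro-2H-chromen-8-yl}methyl)-2,6-dimethylhepta-2,6-dienoic acid (CNP0184919.1)
Conditions: LiOH (5 equiv), THF–MeOH–H2O (3:1:1), 35 °C; then 1 M HCl to pH 3, 0 °C
Reagents that add atoms: lithium hydroxide [Li+].[OH-] (its oxygen becomes a carboxyl oxygen)
Why: Saponification works because the core is present as the stabilised triketone anion, which resists nucleophilic attack and a second deprotonation; no stereocentre is touched and the acid-labile prenyl and chromene units see only a brief cold acidification.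

**Compound list**
1 | tiglic acid | C/C=C(\C)C(=O)O | starting material
2 | (R)-2-methylbutanoic acid | CC[C@@H](C)C(=O)O | intermediate
3 | phloroglucinol | Oc1cc(O)cc(O)c1 | starting material
4 | (R)-2-methylbutanoyl chloride | CC[C@@H](C)C(=O)Cl | intermediate
5 | (2R)-2-methyl-1-(2,4,6-trihydroxyphenyl)butan-1-one | CC[C@@H](C)C(=O)c1c(O)cc(O)cc1O | intermediate
6 | 3-methylbut-2-enal | CC(C)=CC=O | starting material
7 | ortho-quinone methide: 3,5-dihydroxy-4-[(2R)-2-methylbutanoyl]-6-[(Z)-3-methylbut-2-enylidene]cyclohexa-2,4-dien-1-one | CC[C@@H](C)C(=O)C1=C(O)/C(=C/C=C(C)C)C(=O)C=C1O | intermediate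
8 | (2R)-1-(5,7-dihydroxy-2,2-dimethyl-2H-chromen-6-yl)-2-methylbutan-1-one | CC[C@@H](C)C(=O)c1c(O)cc2OC(C)(C)C=Cc2c1O | intermediate
9 | acetylacetone | CC(=O)CC(C)=O | starting material
10 | methyl (E)-4-bromo-2-methylbut-2-enoate | BrC/C=C(\C)C(=O)OC | starting material
11 | methyl (2E)-5-acetyl-2-methyl-6-oxohept-2-enoate | CC(=O)C(C/C=C(\C)C(=O)OC)C(C)=O | intermediate
12 | methyl (2E)-5,5-diacetyl-6-hydroxy-2-methylhex-2-enoate | CC(=O)C(CO)(C/C=C(\C)C(=O)OC)C(C)=O | intermediate
13 | methyl (2E)-5-acetyl-2-methylhexa-2,5-dienoate | CC(=O)C(=C)C/C=C(\C)C(=O)OC | intermediate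
14 | methyl (2E,5R)-5-acetyl-6-{5,7-dihydroxy-2,2-dimethyl-6-[(2R)-2-methylbutanoyl]-2H-chromen-8-yl}-2-methylhex-2-enoate | CC(=O)[C@H](C/C=C(\C)C(=O)OC)Cc1c(O)c(C(=O)[C@H](C)CC)c(O)c2C=CC(C)(C)Oc12 | intermediate
15 | methyl (2E,5R)-5-({5,7-dihydroxy-2,2-dimethyl-6-[(2R)-2-methylbutanoyl]-2H-chromen-8-yl}methyl)-2,6-dimethylhepta-2,6-dienoate | C=C(C)[C@H](C/C=C(\C)C(=O)OC)Cc1c(O)c(C(=O)[C@H](C)CC)c(O)c2C=CC(C)(C)Oc12 | intermediate
16 | prenyl bromide | CC(C)=CCBr | starting material
17 | methyl ester of the target (8R,5R,2R,E) | C=C(C)[C@H](C/C=C(\C)C(=O)OC)C[C@]1(CC=C(C)C)C(O)=C(C(=O)[C@H](C)CC)C(=O)C2=C1OC(C)(C)C=C2 | intermediate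
18 | CNP0184919.1 | C=C(C)[C@H](C/C=C(\C)C(=O)O)C[C@]1(CC=C(C)C)C(O)=C(C(=O)[C@H](C)CC)C(=O)C2=C1OC(C)(C)C=C2 | target

**Count:** 9 steps in total. The longest linear sequence is 7 steps (1, 2, 3, 6, 7, 8, 9).

**Three steps most likely to fail**

Step 8 (new method; risks are low facial selectivity or O-alkylation). The fallback sets out from 15 and 16 and comes back at 17. Catalyst control is given up for the classical alkylative dearomatisation with an achiral base: LiN(SiMe3)2 (2.2 equiv), THF, 0 °C, then 16. This gives 17 together with its C8 epimer, methyl (2E,5R)-5-({(8S)-7-hydroxy-2,2-dimethyl-6-[(2R)-2-methylbutanoyl]-8-(3-methylbut-2-en-1-yl)-5-oxo-5,8-dihydro-2H-chromen-8-yl}methyl)-2,6-dimethylhepta-2,6-dienoate F3. Two stereocentres are already fixed, so the pair are diastereomers. They are separated on silica or by preparative HPLC, and pure 17 goes on to step 9.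

Step 6 (new method; risks are low reactivity of the chelated phenol or poor protonation selectivity). The fallback sets out from 8 and 13 and comes back at 14. The conjugate addition is run as the known base-catalysed Michael addition of an acylphloroglucinol to a vinyl ketone (Et3N 20 mol %, MeCN, rt). This gives 14 and its C5 epimer, methyl (2E,5S)-5-acetyl-6-{5,7-dihydroxy-2,2-dimethyl-6-[(2R)-2-methylbutanoyl]-2H-chromen-8-yl}-2-methylhex-2-enoate F2, in about equal amounts. The diastereomers are separated by preparative HPLC. F2 is re-equilibrated through its methyl ketone enolate with DBU and recycled; the acyl centre stays protected as the chelated phenolate. In this way the material converges on 14.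

Step 3 (risks are the regioisomer ratio and bis-chromene formation). The fallback sets out from 5 and comes back at 8. The most acidic, never-chelated para hydroxyl is O-alkylated with 3-chloro-3-methylbut-1-yne (K2CO3, KI, CuI cat., acetone, reflux). This gives the propargyl ether (2R)-1-{2,6-dihydroxy-4-[(2-methylbut-3-yn-2-yl)oxy]phenyl}-2-methylbutan-1-one F1. Heating F1 in N,N-diethylaniline at 160 °C triggers aromatic propargyl Claisen rearrangement, 1,5-hydrogen shift and oxa-6π closure. The ether oxygen is para to the acyl group and both ortho carbons are equivalent, so only 8 can form.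

**Further compounds**
F1 | step 3 | (2R)-1-{2,6-dihydroxy-4-[(2-methylbut-3-yn-2-yl)oxy]phenyl}-2-methylbutan-1-one | CC[C@@H](C)C(=O)c1c(O)cc(OC(C)(C)C#C)cc1O
F2 | step 6 | methyl (2E,5S)-5-acetyl-6-{5,7-dihydroxy-2,2-dimethyl-6-[(2R)-2-methylbutanoyl]-2H-chromen-8-yl}-2-methylhex-2-enoate | CC(=O)[C@@H](C/C=C(\C)C(=O)OC)Cc1c(O)c(C(=O)[C@H](C)CC)c(O)c2C=CC(C)(C)Oc12
F3 | step 8 | methyl (2E,5R)-5-({(8S)-7-hydroxy-2,2-dimethyl-6-[(2R)-2-methylbutanoyl]-8-(3-methylbut-2-en-1-yl)-5-oxo-5,8-dihydro-2H-chromen-8-yl}methyl)-2,6-dimethylhepta-2,6-dienoate | C=C(C)[C@H](C/C=C(\C)C(=O)OC)C[C@@]1(CC=C(C)C)C(O)=C(C(=O)[C@H](C)CC)C(=O)C2=C1OC(C)(C)C=C2
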